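The only stereocentre, C2 of the flavanone, is the β-carbon of the ring C enone (C4=O, C3, C2) and carries ring B as its single carbon substituent. The C2–C1' bond is therefore made by a catalytic enantioselective conjugate arylation: a 2-unsubstituted 5-benzyloxy-7-methoxychromone accepts at C2 the aryl group of a boronic acid that already holds the complete 8-arylapigenin half, itself assembled by Suzuki coupling at flavone C8. One operation joins both halves and sets the (2S) configuration; the flavone enone of the nucleophile is 2-aryl-substituted and stays inert. Benzyl ethers on all free phenols allow a final hydrogenolysis that spares the 7-methyl ether.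

Key step: step 7

Assumption: the facial preference of the Pd/t-BuPyOx catalyst on chromones is taken to parallel that on cyclic enones, so the (R)-ligand should give (2S); should the sense prove opposite, the (S)-ligand is used with no other change.

Step 1
Reactants: 1 apigenin
Product: 2 5,7-bis(benzyloxy)-2-[4-(benzyloxy)phenyl]-4H-chromen-4-one
Conditions: BnBr (4.5 equiv), K2CO3 (6 equiv), DMF, 80 °C
Reagents that add atoms: benzyl bromide, BrCc1ccccc1
Why: Williamson etherification of all three phenols, with excess reagent and heat to force the chelated 5-OH to react last.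

Step 2
Reactants: 2 5,7-bis(benzyloxy)-2-[4-(benzyloxy)phenyl]-4H-chromen-4-one
Product: 3 5,7-bis(benzyloxy)-2-[4-(benzyloxy)phenyl]-8-iodo-4H-chromen-4-one
Conditions: N-iodosuccinimide (1.05 equiv), CF3CO2H (cat.), MeCN/CH2Cl2, 0 °C to rt
Reagents that add atoms: N-iodosuccinimide, O=C1CCC(=O)N1I
Why: Electrophilic aromatic iodination of the most electron-rich ring A, which in fully etherified 5,7-dioxygenated flavones should occur at C8 (ortho to the 7-ether and O1, para to the 5-ether) and not at C6.

Step 3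
Reactants: 3 5,7-bis(benzyloxy)-2-[4-(benzyloxy)phenyl]-8-iodo-4H-chromen-4-one; 4 [2-(benzyloxy)-5-chlorophenyl]boronic acid (1.5 equiv)
Product: 5 8-[2-(benzyloxy)-5-chlorophenyl]-5,7-bis(benzyloxy)-2-[4-(benzyloxy)phenyl]-4H-chromen-4-one
Conditions: Pd(PPh3)4 (5 mol%), K2CO3 (aq.), DME, 85 °C
Reagents that add atoms: none
Why: Suzuki–Miyaura coupling in which zerovalent palladium inserts into the C–I bond only, the electron-rich aryl chloride being inert to this catalyst, so the C8–aryl bond should form with the chlorine kept as the handle for boron.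

Step 4
Reactants: 5 8-[2-(benzyloxy)-5-chlorophenyl]-5,7-bis(benzyloxy)-2-[4-(benzyloxy)phenyl]-4H-chromen-4-one
Product: 6 {4-(benzyloxy)-3-[5,7-bis(benzyloxy)-2-(4-(benzyloxy)phenyl)-4-oxo-4H-chromen-8-yl]phenyl}boronic acid
Conditions: XPhos-Pd(2'-amino-1,1'-biphenyl-2-yl)Cl (second-generation XPhos palladacycle, 2 mol%), XPhos (4 mol%), B2(OH)4 (3 equiv), KOAc (3 equiv), EtOH/THF, 80 °C; aqueous work-up
Reagents that add atoms: tetrahydroxydiboron, OB(O)B(O)O
Why: Miyaura-type borylation of an aryl chloride with tetrahydroxydiboron under a bulky biarylphosphine palladium catalyst should give the free boronic acid directly, the flavone and benzyl ethers being inert to acetate base.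

Step 5
Reactants: 7 1-(2,6-dihydroxy-4-methoxyphenyl)ethan-1-one
Product: 8 1-[2-(benzyloxy)-6-hydroxy-4-methoxyphenyl]ethan-1-one
Conditions: BnBr (1.05 equiv), K2CO3, acetone, reflux
Reagents that add atoms: benzyl bromide, BrCc1ccccc1
Why: Williamson mono-etherification of a symmetric diol, which should stop after one alkylation because the remaining hydroxyl is locked in a hydrogen bond to the ketone.

Step 6
Reactants: 8 1-[2-(benzyloxy)-6-hydroxy-4-methoxyphenyl]ethan-1-one
Product: 10 5-(benzyloxy)-7-methoxy-4H-chromen-4-one, via enaminone 9 (not isolated)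
Conditions: Me2NCH(OMe)2 (3 equiv), toluene, 100 °C; then conc. HCl, CH2Cl2, 40 °C
Reagents that add atoms: N,N-dimethylformamide dimethyl acetal, COC(OC)N(C)C
Why: Enaminone formation at the acetyl methyl group followed by acid-promoted 6-endo addition of the free phenol and loss of dimethylamine is the standard chromone synthesis from 2-hydroxyacetophenones.

Step 7
Reactants: 6 {4-(benzyloxy)-3-[5,7-bis(benzyloxy)-2-(4-(benzyloxy)phenyl)-4-oxo-4H-chromen-8-yl]phenyl}boronic acid (limiting); 10 5-(benzyloxy)-7-methoxy-4H-chromen-4-one (3 equiv)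
Product: 11 (2S)-5-(benzyloxy)-2-{4-(benzyloxy)-3-[5,7-bis(benzyloxy)-2-(4-(benzyloxy)phenyl)-4-oxo-4H-chromen-8-yl]phenyl}-7-methoxychroman-4-one
Conditions: Pd(OCOCF3)2 (10 mol%), (R)-t-BuPyOx [(R)-4-tert-butyl-2-(pyridin-2-yl)-4,5-dihydrooxazole, 12 mol%], NH4PF6 (30 mol%), H2O (5 equiv), ClCH2CH2Cl, 60 °C
Reagents that add atoms: none
Why: Transmetalation of boronic acid 6 to the cationic (t-BuPyOx) complex of divalent palladium gives an arylpalladium cation, which binds the C2=C3 bond of chromone 10 and inserts it so that the aryl group is delivered to C2; protonolysis of the resulting palladium enolate by water releases the flavanone and returns the catalyst without change of oxidation state. The closest known reaction type is the palladium-catalysed asymmetric conjugate addition of arylboronic acids to chromones with pyridine-oxazoline ligands, which gives flavanones directly. No ring is closed: ring C is already present in 10 and only the exocyclic C2–C1' bond is formed. The C2 stereocentre is under catalyst control: the tert-butyl group of the ligand blocks one enone face in the insertion transition state, and the (R)-ligand is chosen so that the aryl group reaches the Re face of C2 (O1 > C3 > H) to give (2S). The step needs chemoselectivity between two enones and a product that does not racemise: the 2-aryl-substituted flavone enone of 6 and 11 should not insert whereas the unhindered 2-H chromone does, the non-basic aqueous medium avoids the retro-oxa-Michael ring opening that racemises flavanones, and the 5-O-benzyl group prevents chelation of palladium by a peri-hydroxy ketone.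

Step 8
Reactants: 11 (2S)-5-(benzyloxy)-2-{4-(benzyloxy)-3-[5,7-bis(benzyloxy)-2-(4-(benzyloxy)phenyl)-4-oxo-4H-chromen-8-yl]phenyl}-7-methoxychroman-4-one
Product: 12 (2S)-5-hydroxy-2-{4-hydroxy-3-[5,7-dihydroxy-2-(4-hydroxyphenyl)-4-oxo-4H-chromen-8-yl]phenyl}-7-methoxychroman-4-one (target)
Conditions: H2 (1 atm), 10% Pd/C, THF/MeOH, rt, stopped after uptake for five benzyl groups
Reagents that add atoms: none
Why: Catalytic hydrogenolysis should cleave the five benzyl ethers while the aryl methyl ether, the flavone double bond, both ketones and the C2 stereocentre remain untouched under these mild conditions.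

Compound list
1 | apigenin | O=c1cc(-c2ccc(O)cc2)oc2cc(O)cc(O)c12 | starting material
2 | 5,7-bis(benzyloxy)-2-[4-(benzyloxy)phenyl]-4H-chromen-4-one | O=c1cc(-c2ccc(OCc3ccccc3)cc2)oc2cc(OCc3ccccc3)cc(OCc3ccccc3)c12 | intermediate
3 | 5,7-bis(benzyloxy)-2-[4-(benzyloxy)phenyl]-8-iodo-4H-chromen-4-one | O=c1cc(-c2ccc(OCc3ccccc3)cc2)oc2c(I)c(OCc3ccccc3)cc(OCc3ccccc3)c12 | intermediate
4 | [2-(benzyloxy)-5-chlorophenyl]boronic acid | OB(O)c1cc(Cl)ccc1OCc1ccccc1 | starting material
5 | 8-[2-(benzyloxy)-5-chlorophenyl]-5,7-bis(benzyloxy)-2-[4-(benzyloxy)phenyl]-4H-chromen-4-one | O=c1cc(-c2ccc(OCc3ccccc3)cc2)oc2c(-c3cc(Cl)ccc3OCc3ccccc3)c(OCc3ccccc3)cc(OCc3ccccc3)c12 | intermediate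
6 | {4-(benzyloxy)-3-[5,7-bis(benzyloxy)-2-(4-(benzyloxy)phenyl)-4-oxo-4H-chromen-8-yl]phenyl}boronic acid | O=c1cc(-c2ccc(OCc3ccccc3)cc2)oc2c(-c3cc(B(O)O)ccc3OCc3ccccc3)c(OCc3ccccc3)cc(OCc3ccccc3)c12 | intermediate
7 | 1-(2,6-dihydroxy-4-methoxyphenyl)ethan-1-one | CC(=O)c1c(O)cc(OC)cc1O | starting material
8 | 1-[2-(benzyloxy)-6-hydroxy-4-methoxyphenyl]ethan-1-one | CC(=O)c1c(O)cc(OC)cc1OCc1ccccc1 | intermediate
9 | (E)-1-[2-(benzyloxy)-6-hydroxy-4-methoxyphenyl]-3-(dimethylamino)prop-2-en-1-one | CN(C)/C=C/C(=O)c1c(O)cc(OC)cc1OCc1ccccc1 | intermediate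
10 | 5-(benzyloxy)-7-methoxy-4H-chromen-4-one | COc1cc(OCc2ccccc2)c2c(c1)occc2=O | intermediate
11 | (2S)-5-(benzyloxy)-2-{4-(benzyloxy)-3-[5,7-bis(benzyloxy)-2-(4-(benzyloxy)phenyl)-4-oxo-4H-chromen-8-yl]phenyl}-7-methoxychroman-4-one | COc1cc(OCc2ccccc2)c3c(c1)O[C@H](c4ccc(OCc5ccccc5)c(-c5c(OCc6ccccc6)cc(OCc6ccccc6)c6c(=O)cc(-c7ccc(OCc8ccccc8)cc7)oc56)c4)CC3=O | intermediate
12 | (2S)-5-hydroxy-2-{4-hydroxy-3-[5,7-dihydroxy-2-(4-hydroxyphenyl)-4-oxo-4H-chromen-8-yl]phenyl}-7-methoxychroman-4-one | COc1cc(O)c2c(c1)O[C@H](c1ccc(O)c(-c3c(O)cc(O)c4c(=O)cc(-c5ccc(O)cc5)oc34)c1)CC2=O | target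

Total step count: 8. Longest linear sequence: 6 steps (steps 1, 2, 3, 4, 7, 8).

Steps most likely to fail

Step 7. Insertion of the electron-rich, doubly oxygen-donated chromone may be slower than protodeboronation or homocoupling of the electron-rich boronic acid, and the para-alkoxy aryl group may erode facial selectivity. The fallback gives up the conjugate arylation and closes ring C by oxa-Michael addition instead. It sets out from iodide 3 and uses acetophenone 8. Commercial 4-(benzyloxy)-3-bromobenzaldehyde is borylated (B2pin2, Pd(dppf)Cl2, KOAc, dioxane, 90 °C) to 4-(benzyloxy)-3-(4,4,5,5-tetramethyl-1,3,2-dioxaborolan-2-yl)benzaldehyde F1. Suzuki coupling of F1 with 3 (Pd(PPh3)4, K2CO3, DME/H2O, 85 °C) should give the biaryl aldehyde F2. Claisen–Schmidt condensation of F2 with 8 (KOH, EtOH/THF, rt) should give the 2'-hydroxychalcone F3. Heating F3 with NaOAc in EtOH should close ring C to the racemic flavanone F4. Preparative HPLC on a cellulose tris(3,5-dimethylphenylcarbamate) phase then delivers the (2S) enantiomer, which is compound 11, where the route is rejoined; the (2R) enantiomer can be re-equilibrated with base and recycled.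

Step 4. The C–Cl bond may be reduced instead of borylated, and the free boronic acid may be lost to protodeboronation or to boroxine mixtures on isolation. The fallback sets out from chloride 5 and carries boron through as a protected ester that can be purified by chromatography. Miyaura borylation with B2pin2 (Pd2(dba)3, XPhos, KOAc, dioxane, 110 °C) should give the pinacol boronate F5. Oxidative cleavage of the pinacol unit (NaIO4, NH4OAc, acetone/H2O, rt) then releases boronic acid 6, where the route is rejoined.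

Step 3. Transmetalation at the doubly ortho-flanked C8–palladium centre may be slow enough for protodeboronation of the ortho-alkoxy boronic acid and reductive deiodination to take over. The fallback sets out from iodide 3 and replaces the boron nucleophile by a more reactive organozinc (Negishi coupling). Commercial 2-bromo-4-chlorophenol is benzylated (BnBr, K2CO3, acetone) to 1-(benzyloxy)-2-bromo-4-chlorobenzene F6. Bromine–lithium exchange (n-BuLi, THF, −78 °C) gives [2-(benzyloxy)-5-chlorophenyl]lithium F7, which is transmetalated with ZnCl2 to [2-(benzyloxy)-5-chlorophenyl]zinc chloride F8. Coupling of F8 with 3 (Pd(OAc)2, SPhos, THF, 50 °C) should give 5, where the route is rejoined; the organozinc tolerates the flavone carbonyl and the aryl chloride is not touched at this temperature.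

Further compounds
F1 | step 7 | 4-(benzyloxy)-3-(4,4,5,5-tetramethyl-1,3,2-dioxaborolan-2-yl)benzaldehyde | O=Cc1ccc(OCc2ccccc2)c(B2OC(C)(C)C(C)(C)O2)c1
F2 | step 7 | 4-(benzyloxy)-3-[5,7-bis(benzyloxy)-2-(4-(benzyloxy)phenyl)-4-oxo-4H-chromen-8-yl]benzaldehyde | O=Cc1ccc(OCc2ccccc2)c(-c2c(OCc3ccccc3)cc(OCc3ccccc3)c3c(=O)cc(-c4ccc(OCc5ccccc5)cc4)oc23)c1
F3 | step 7 | (E)-1-[2-(benzyloxy)-6-hydroxy-4-methoxyphenyl]-3-{4-(benzyloxy)-3-[5,7-bis(benzyloxy)-2-(4-(benzyloxy)phenyl)-4-oxo-4H-chromen-8-yl]phenyl}prop-2-en-1-one | COc1cc(O)c(C(=O)/C=C/c2ccc(OCc3ccccc3)c(-c3c(OCc4ccccc4)cc(OCc4ccccc4)c4c(=O)cc(-c5ccc(OCc6ccccc6)cc5)oc34)c2)c(OCc2ccccc2)c1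
F4 | step 7 | racemic 5-(benzyloxy)-2-{4-(benzyloxy)-3-[5,7-bis(benzyloxy)-2-(4-(benzyloxy)phenyl)-4-oxo-4H-chromen-8-yl]phenyl}-7-methoxychroman-4-one | COc1cc(OCc2ccccc2)c3c(c1)OC(c4ccc(OCc5ccccc5)c(-c5c(OCc6ccccc6)cc(OCc6ccccc6)c6c(=O)cc(-c7ccc(OCc8ccccc8)cc7)oc56)c4)CC3=O
F5 | step 4 | 8-[2-(benzyloxy)-5-(4,4,5,5-tetramethyl-1,3,2-dioxaborolan-2-yl)phenyl]-5,7-bis(benzyloxy)-2-[4-(benzyloxy)phenyl]-4H-chromen-4-one | O=c1cc(-c2ccc(OCc3ccccc3)cc2)oc2c(-c3cc(B4OC(C)(C)C(C)(C)O4)ccc3OCc3ccccc3)c(OCc3ccccc3)cc(OCc3ccccc3)c12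
F6 | step 3 | 1-(benzyloxy)-2-bromo-4-chlorobenzene | Clc1ccc(OCc2ccccc2)c(Br)c1
F7 | step 3 | [2-(benzyloxy)-5-chlorophenyl]lithium | [Li]c1cc(Cl)ccc1OCc1ccccc1
F8 | step 3 | [2-(benzyloxy)-5-chlorophenyl]zinc chloride | Cl[Zn]c1cc(Cl)ccc1OCc1ccccc1
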